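**Retrosynthetic overview**

1. Halimane numbering is used (ring A = C1–C5 and C10, ring B = C5–C10). In ring A the acyl carbon C2 is tied to C5 once through C3–C4 and once through the enone carbons C1=C10. Taking out C1 and C10 leaves a cyclobutanone C2–C3–C4–C5, and C10 is also the atom from which ring B (C6–C9) hangs.
2. Key disconnection C1–C2 and C5–C10: cyclobutanone 25, whose C5 carries a four-carbon tether ending in the alkyne C10≡C1. Rhodium-catalysed C2–C5 activation with alkyne insertion enlarges the four-membered ring to ring A and closes ring B in the same operation (last step; ring order: cyclobutane, then B and A together).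
3. 25 ⇐ bond C5–C6: SAMP-hydrazone alkylation of a 3-methyl-3-(cage ortho ester)cyclobutanone with iodide 14; this sets C5, and C4 relative to it.
4. 14 ⇐ δ-lactone 9: C8 and C9 come from two enolate alkylations of (R)-4-methyl-δ-valerolactone 3; the side-chain iodide 7 (C11–C15, with C13) is cut from the same lactone.
5. Chirality sources: half ester 1 (C8, C13) and SAMP (C5, and with it C4); C9 follows from C8 by substrate control.

Key step: step 18

Remark: the SAMP azaenolate of a cyclobutanone is assumed to be alkylated in the same facial sense as those of five- and six-membered ketones.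

**Route**

Step 1
Reactants: 1 methyl hydrogen (R)-3-methylglutarate
Product: 3 (R)-4-methyloxan-2-one, via methyl (R)-5-hydroxy-3-methylpentanoate 2 (not isolated)
Conditions: BH3·SMe2, THF, 0 °C to rt; H2O; then TsOH (cat.), toluene, 80 °C
Reagents that add atoms: none
Why: Chemoselective borane reduction of the free acid beside the methyl ester, then acid-catalysed lactonisation; the stereocentre is not touched, and because the lactone carbonyl is the former ester carbon the (R) descriptor is kept.

Step 2
Reactants: 3 (R)-4-methyloxan-2-one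
Product: 5 (S)-5-iodo-3-methylpentanoic acid, via trimethylsilyl (S)-5-iodo-3-methylpentanoate 4 (not isolated)
Conditions: Me3SiI, CH2Cl2, rt; then H2O
Reagents that add atoms: iodotrimethylsilane, C[Si](C)(C)I
Why: Silyl iodide cleavage of a lactone: iodide attacks the O–CH2 carbon of the silylated lactone by SN2 and water frees the acid; the stereocentre is remote and keeps its geometry.

Step 3
Reactants: 5 (S)-5-iodo-3-methylpentanoic acid
Product: 6 (S)-5-iodo-3-methylpentan-1-ol
Conditions: BH3·THF, THF, 0 °C to rt; H2O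
Reagents that add atoms: none
Why: Borane reduces the carboxylic acid selectively and should leave the primary iodide intact (chemoselective BH3 reduction).

Step 4
Reactants: 6 (S)-5-iodo-3-methylpentan-1-ol
Product: 7 (S)-tert-butyl[(5-iodo-3-methylpentyl)oxy]dimethylsilane
Conditions: t-BuMe2SiCl, imidazole, CH2Cl2, 0 °C to rt
Reagents that add atoms: tert-butyldimethylsilyl chloride, CC(C)(C)[Si](C)(C)Cl
Why: Standard silylation of a primary alcohol, faster than intramolecular ether formation under these mild conditions.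

Step 5
Reactants: 3 (R)-4-methyloxan-2-one
Product: 8 (3S,4R)-3,4-dimethyloxan-2-one
Conditions: LiN(i-Pr)2, THF, −78 °C; MeI, −78 to −40 °C
Reagents that add atoms: iodomethane, CI
Why: Kinetic lactone enolate alkylation; MeI should enter anti to the C4 methyl (trans product), and this centre is enolised again in step 6, so its ratio is of no consequence.

Step 6
Reactants: 8 (3S,4R)-3,4-dimethyloxan-2-one; 7 (S)-tert-butyl[(5-iodo-3-methylpentyl)oxy]dimethylsilane
Product: 9 (3S,4R)-3-[(3R)-5-(tert-butyldimethylsilyloxy)-3-methylpentyl]-3,4-dimethyloxan-2-one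
Conditions: LiN(i-Pr)2, THF, −78 °C; HMPA, then 7, −78 to −20 °C
Reagents that add atoms: none
Why: Second lactone enolate alkylation forms the quaternary carbon (C9 of the target): in the half-chair enolate the C4 methyl sits pseudoaxial to avoid A(1,2) strain with the C3 methyl, and the iodide attacks the opposite face, so the side chain ends trans to the C4 methyl.

Step 7
Reactants: 9 (3S,4R)-3-[(3R)-5-(tert-butyldimethylsilyloxy)-3-methylpentyl]-3,4-dimethyloxan-2-one
Product: 10 (3S,4R)-3-[(3R)-5-(tert-butyldimethylsilyloxy)-3-methylpentyl]-3,4-dimethyloxan-2-ol (both anomers)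
Conditions: i-Bu2AlH, CH2Cl2, −78 °C; aq. potassium sodium tartrate
Reagents that add atoms: none
Why: Partial reduction of a lactone to the lactol; the tetrahedral aluminate is stable at −78 °C and the neighbouring quaternary carbon slows over-reduction.

Step 8
Reactants: 10 (3S,4R)-3-[(3R)-5-(tert-butyldimethylsilyloxy)-3-methylpentyl]-3,4-dimethyloxan-2-ol
Product: 11 (3R,4S,7R)-9-(tert-butyldimethylsilyloxy)-4-ethynyl-3,4,7-trimethylnonan-1-ol
Conditions: dimethyl (1-diazo-2-oxopropyl)phosphonate, K2CO3, MeOH, rt to 40 °C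
Reagents that add atoms: dimethyl (1-diazo-2-oxopropyl)phosphonate (Ohira–Bestmann reagent), CC(=O)C(=[N+]=[N-])P(=O)(OC)OC
Why: Seyferth–Gilbert homologation through the open hydroxy aldehyde form of the lactol gives the terminal alkyne (C10≡C1) and frees the C6 hydroxyl; the α-carbon is quaternary and cannot epimerise.

Step 9
Reactants: 11 (3R,4S,7R)-9-(tert-butyldimethylsilyloxy)-4-ethynyl-3,4,7-trimethylnonan-1-ol
Product: 13 (3R,4S,7R)-9-(tert-butyldimethylsilyloxy)-3,4,7-trimethyl-4-[(trimethylsilyl)ethynyl]nonan-1-ol, via the O,C-bis(trimethylsilyl) derivative 12 (not isolated)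
Conditions: n-BuLi (2.2 equiv), THF, −78 to 0 °C; Me3SiCl (2.5 equiv); then 1 M aq. HCl, 0 °C, 10 min
Reagents that add atoms: chlorotrimethylsilane, C[Si](C)(C)Cl
Why: Alkoxide/acetylide dianion formation, double silylation and selective acidic cleavage of the labile O–SiMe3 bond; the acidic alkyne C–H is masked for step 14.

Step 10
Reactants: 13 (3R,4S,7R)-9-(tert-butyldimethylsilyloxy)-3,4,7-trimethyl-4-[(trimethylsilyl)ethynyl]nonan-1-ol
Product: 14 tert-butyl{[(3R,6S,7R)-9-iodo-3,6,7-trimethyl-6-[(trimethylsilyl)ethynyl]nonyl]oxy}dimethylsilane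
Conditions: I2, PPh3, imidazole, CH2Cl2, 0 °C to rt
Reagents that add atoms: iodine, II
Why: Appel-type iodination of an unhindered primary alcohol by SN2 displacement of the alkoxyphosphonium ion.

Step 11
Reactants: 15 1-methyl-3-oxocyclobutane-1-carboxylic acid; 16 (3-methyloxetan-3-yl)methanol
Product: 17 (3-methyloxetan-3-yl)methyl 1-methyl-3-oxocyclobutane-1-carboxylate
Conditions: DCC, DMAP (cat.), CH2Cl2, 0 °C to rt
Reagents that add atoms: none
Why: Steglich esterification of a hindered acid with a primary alcohol.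

Step 12
Reactants: 17 (3-methyloxetan-3-yl)methyl 1-methyl-3-oxocyclobutane-1-carboxylate
Product: 18 3-methyl-3-(4-methyl-2,6,7-trioxabicyclo[2.2.2]octan-1-yl)cyclobutan-1-one
Conditions: BF3·OEt2 (0.25 equiv), CH2Cl2, −15 °C to rt; Et3N quench
Reagents that add atoms: none
Why: Lewis acid-promoted rearrangement of an oxetanylmethyl ester to the bicyclic (OBO) ortho ester, which turns the carboxyl group into a base-stable substituent far bulkier than the methyl group beside it.

Step 13
Reactants: 18 3-methyl-3-(4-methyl-2,6,7-trioxabicyclo[2.2.2]octan-1-yl)cyclobutan-1-one; 19 SAMP, (S)-1-amino-2-(methoxymethyl)pyrrolidine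
Product: 20 SAMP hydrazone of 18 (both C=N isomers)
Conditions: cyclohexane, 4 Å molecular sieves, 60 °C
Reagents that add atoms: none
Why: Neutral hydrazone condensation of a reactive strained ketone; the ortho ester tolerates these acid-free conditions.

Step 14
Reactants: 20 SAMP hydrazone of 18 (2.5 equiv); 14 tert-butyl{[(3R,6S,7R)-9-iodo-3,6,7-trimethyl-6-[(trimethylsilyl)ethynyl]nonyl]oxy}dimethylsilane (1.0 equiv)
Product: 21 SAMP hydrazone of (2R,3S)-2-[(3R,4S,7R)-9-(tert-butyldimethylsilyloxy)-3,4,7-trimethyl-4-[(trimethylsilyl)ethynyl]nonyl]-3-methyl-3-(4-methyl-2,6,7-trioxabicyclo[2.2.2]octan-1-yl)cyclobutan-1-one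
Conditions: LiN(i-Pr)2 (2.4 equiv), THF, 0 °C; cool to −100 °C, add 14, warm slowly to −20 °C
Reagents that add atoms: none
Why: Enders SAMP-hydrazone alkylation: the auxiliary leaves one face of the lithium azaenolate open and so fixes C5, while the cage ortho ester on the neighbouring carbon blocks its own side, so the chain should end cis to the methyl and trans to the masked carboxyl (C4 relative to C5); because the ketone is prochiral only the azaenolate in which both controls point to the same face should react at a useful rate, which is why the inexpensive hydrazone is in excess and the iodide is limiting.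

Step 15
Reactants: 21 SAMP hydrazone from step 14
Product: 23 methyl (1S,2R)-2-[(3R,4S,7R)-9-(tert-butyldimethylsilyloxy)-4-ethynyl-3,4,7-trimethylnonyl]-3-{[(2S)-2-(methoxymethyl)pyrrolidin-1-yl]imino}-1-methylcyclobutane-1-carboxylate, via the 3-hydroxy-2-(hydroxymethyl)-2-methylpropyl ester 22 (not isolated)
Conditions: PPTS (0.2 equiv), THF/H2O 5:1, rt; evaporate THF; then K2CO3, MeOH, 40 °C
Reagents that add atoms: water, O; methanol, CO
Why: Mild acid opens the ortho ester to its diol ester, and base-mediated transesterification then gives the methyl ester while cleaving the alkynyl C–Si bond; the ketone stays masked as the hydrazone, so C5 cannot epimerise in base.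

Step 16
Reactants: 23 hydrazone methyl ester from step 15
Product: 24 methyl (1S,2R)-2-[(3R,4S,7R)-4-ethynyl-9-hydroxy-3,4,7-trimethylnonyl]-1-methyl-3-oxocyclobutane-1-carboxylate
Conditions: saturated aq. oxalic acid/THF 1:2, rt, 12 h; NaHCO3 work-up
Reagents that add atoms: water, O
Why: Oxalic acid hydrolysis of the SAMP hydrazone, the standard epimerisation-free cleavage, should also hydrolyse the primary silyl ether at this acidity; SAMP can be recovered.

Step 17
Reactants: 24 keto alcohol from step 16
Product: 25 methyl (1S,2R)-2-[(3R,4S,7R)-9-acetoxy-4-ethynyl-3,4,7-trimethylnonyl]-1-methyl-3-oxocyclobutane-1-carboxylate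
Conditions: Ac2O, pyridine, DMAP (cat.), CH2Cl2, 0 °C
Reagents that add atoms: acetic anhydride, CC(=O)OC(C)=O
Why: Standard acetylation of the primary alcohol; pyridine is far too weak a base to enolise the cyclobutanone.

Step 18
Reactants: 25 methyl (1S,2R)-2-[(3R,4S,7R)-9-acetoxy-4-ethynyl-3,4,7-trimethylnonyl]-1-methyl-3-oxocyclobutane-1-carboxylate
Product: 26 methyl (4S,5S,8R,9S,13R)-15-acetoxy-2-oxohalim-1(10)-en-18-oate (CNP0250576.1)
Conditions: [Rh(CO)2Cl]2 (5 mol %), P[3,5-(CF3)2C6H3]3 (20 mol %), 1,4-dioxane (0.05 M), 130 °C, sealed tube, argon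
Reagents that add atoms: none
Why: Monovalent rhodium inserts into the strained acyl–C5 bond of the cyclobutanone (directly, or by insertion on the less hindered C2–C3 side followed by CO extrusion and re-insertion on the C5 side) to give a five-membered trivalent rhodacycle, the tethered alkyne inserts into the Rh–C5 bond, and acyl–alkenyl reductive elimination releases the enone. The closest known reaction type is the rhodium-catalysed intramolecular carboacylation ("cut-and-sew") of cyclobutanones that carry an alkyne on a tether at the α-carbon, which gives cyclohexenone-fused bicycles. Ring B closes by 6-exo-dig migratory insertion (bond C5–C10); ring A arises from the four-membered ring by insertion of C10 and C1 between C5 and C2 (bonds C5–C10 and C1–C2 made, C2–C5 broken), with about 26 kcal/mol of ring strain as driving force. No stereocentre is created: C5 keeps its configuration because the Rh–C5 bond is made and broken with retention, C4, C8, C9 and C13 are not touched, and C10 becomes trigonal. The step needs cleavage on the substituted side of the ketone and insertion faster than loss of CO to a cyclopropane: only rhodium bound to C5 can reach the alkyne (exo insertion gives the six-membered ring, endo would need a seven-membered one), and the CO-bearing precatalyst with the π-acidic, bulky phosphine should hold back decarbonylation. The terminal alkyne puts rhodium on the unhindered C1, and its quaternary propargylic carbon should slow alkyne oligomerisation.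

**Compound list**

1 | methyl hydrogen (R)-3-methylglutarate | OC(=O)C[C@@H](C)CC(=O)OC | starting material
2 | methyl (R)-5-hydroxy-3-methylpentanoate | OCC[C@@H](C)CC(=O)OC | intermediate
3 | (R)-4-methyloxan-2-one | O=C1OCC[C@@H](C)C1 | intermediate
4 | trimethylsilyl (S)-5-iodo-3-methylpentanoate | ICC[C@@H](C)CC(=O)O[Si](C)(C)C | intermediate
5 | (S)-5-iodo-3-methylpentanoic acid | ICC[C@@H](C)CC(O)=O | intermediate
6 | (S)-5-iodo-3-methylpentan-1-ol | ICC[C@@H](C)CCO | intermediate
7 | (S)-tert-butyl[(5-iodo-3-methylpentyl)oxy]dimethylsilane | ICC[C@@H](C)CCO[Si](C)(C)C(C)(C)C | intermediate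
8 | (3S,4R)-3,4-dimethyloxan-2-one | O=C1OCC[C@@H](C)[C@@H]1C | intermediate
9 | (3S,4R)-3-[(3R)-5-(tert-butyldimethylsilyloxy)-3-methylpentyl]-3,4-dimethyloxan-2-one | O=C1OCC[C@@H](C)[C@]1(C)CC[C@@H](C)CCO[Si](C)(C)C(C)(C)C | intermediate
10 | (3S,4R)-3-[(3R)-5-(tert-butyldimethylsilyloxy)-3-methylpentyl]-3,4-dimethyloxan-2-ol (anomers) | OC1OCC[C@@H](C)[C@]1(C)CC[C@@H](C)CCO[Si](C)(C)C(C)(C)C | intermediate
11 | (3R,4S,7R)-9-(tert-butyldimethylsilyloxy)-4-ethynyl-3,4,7-trimethylnonan-1-ol | OCC[C@@H](C)[C@@](C)(C#C)CC[C@@H](C)CCO[Si](C)(C)C(C)(C)C | intermediate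
12 | O,C-bis(trimethylsilyl) derivative of 11 | C[Si](C)(C)OCC[C@@H](C)[C@@](C)(C#C[Si](C)(C)C)CC[C@@H](C)CCO[Si](C)(C)C(C)(C)C | intermediate
13 | (3R,4S,7R)-9-(tert-butyldimethylsilyloxy)-3,4,7-trimethyl-4-[(trimethylsilyl)ethynyl]nonan-1-ol | OCC[C@@H](C)[C@@](C)(C#C[Si](C)(C)C)CC[C@@H](C)CCO[Si](C)(C)C(C)(C)C | intermediate
14 | tert-butyl{[(3R,6S,7R)-9-iodo-3,6,7-trimethyl-6-[(trimethylsilyl)ethynyl]nonyl]oxy}dimethylsilane | ICC[C@@H](C)[C@@](C)(C#C[Si](C)(C)C)CC[C@@H](C)CCO[Si](C)(C)C(C)(C)C | intermediate
15 | 1-methyl-3-oxocyclobutane-1-carboxylic acid | CC1(CC(=O)C1)C(O)=O | starting material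
16 | (3-methyloxetan-3-yl)methanol | CC1(CO)COC1 | starting material
17 | (3-methyloxetan-3-yl)methyl 1-methyl-3-oxocyclobutane-1-carboxylate | CC1(COC(=O)C2(C)CC(=O)C2)COC1 | intermediate
18 | 3-methyl-3-(4-methyl-2,6,7-trioxabicyclo[2.2.2]octan-1-yl)cyclobutan-1-one | CC12COC(OC1)(OC2)C1(C)CC(=O)C1 | intermediate
19 | SAMP, (S)-1-amino-2-(methoxymethyl)pyrrolidine | COC[C@@H]1CCCN1N | starting material
20 | SAMP hydrazone of 18: (S)-2-(methoxymethyl)-N-[3-methyl-3-(4-methyl-2,6,7-trioxabicyclo[2.2.2]octan-1-yl)cyclobutylidene]pyrrolidin-1-amine | CC12COC(OC1)(OC2)C1(C)CC(C1)=NN1CCC[C@H]1COC | intermediate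
21 | SAMP hydrazone of (2R,3S)-2-[(3R,4S,7R)-9-(tert-butyldimethylsilyloxy)-3,4,7-trimethyl-4-[(trimethylsilyl)ethynyl]nonyl]-3-methyl-3-(4-methyl-2,6,7-trioxabicyclo[2.2.2]octan-1-yl)cyclobutan-1-one | CC12COC(OC1)(OC2)[C@@]3(C)CC(=NN4CCC[C@H]4COC)[C@@H]3CC[C@@H](C)[C@@](C)(C#C[Si](C)(C)C)CC[C@@H](C)CCO[Si](C)(C)C(C)(C)C | intermediate
22 | 3-hydroxy-2-(hydroxymethyl)-2-methylpropyl (1S,2R)-2-[(3R,4S,7R)-9-(tert-butyldimethylsilyloxy)-3,4,7-trimethyl-4-[(trimethylsilyl)ethynyl]nonyl]-3-{[(2S)-2-(methoxymethyl)pyrrolidin-1-yl]imino}-1-methylcyclobutane-1-carboxylate | OCC(C)(CO)COC(=O)[C@@]1(C)CC(=NN2CCC[C@H]2COC)[C@@H]1CC[C@@H](C)[C@@](C)(C#C[Si](C)(C)C)CC[C@@H](C)CCO[Si](C)(C)C(C)(C)C | intermediate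
23 | methyl (1S,2R)-2-[(3R,4S,7R)-9-(tert-butyldimethylsilyloxy)-4-ethynyl-3,4,7-trimethylnonyl]-3-{[(2S)-2-(methoxymethyl)pyrrolidin-1-yl]imino}-1-methylcyclobutane-1-carboxylate | COC(=O)[C@@]1(C)CC(=NN2CCC[C@H]2COC)[C@@H]1CC[C@@H](C)[C@@](C)(C#C)CC[C@@H](C)CCO[Si](C)(C)C(C)(C)C | intermediate
24 | methyl (1S,2R)-2-[(3R,4S,7R)-4-ethynyl-9-hydroxy-3,4,7-trimethylnonyl]-1-methyl-3-oxocyclobutane-1-carboxylate | COC(=O)[C@@]1(C)CC(=O)[C@@H]1CC[C@@H](C)[C@@](C)(C#C)CC[C@@H](C)CCO | intermediate
25 | methyl (1S,2R)-2-[(3R,4S,7R)-9-acetoxy-4-ethynyl-3,4,7-trimethylnonyl]-1-methyl-3-oxocyclobutane-1-carboxylate | COC(=O)[C@@]1(C)CC(=O)[C@@H]1CC[C@@H](C)[C@@](C)(C#C)CC[C@@H](C)CCOC(C)=O | intermediate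
26 | methyl (4S,5S,8R,9S,13R)-15-acetoxy-2-oxohalim-1(10)-en-18-oate (CNP0250576.1) | COC(=O)[C@@]1(C)CC(=O)C=C2[C@@H]1CC[C@@H](C)[C@]2(C)CC[C@@H](C)CCOC(C)=O | target

**Step count**

Total step count: 18. Longest linear sequence: 14 steps (steps 1, 2, 3, 4, 6, 7, 8, 9, 10, 14, 15, 16, 17, 18).

**Three steps most likely to fail**

Step 18. The rhodacycle may lose CO and collapse to a cyclopropane, rhodium may activate the free alkyne C–H (vinylidene formation, oligomerisation), or insertion next to the quaternary C9 may be too slow. The fallback takes the alkyne out of the C–C activation step. Setting out from 25, semihydrogenation (H2, Pd/CaCO3 poisoned with Pb(OAc)2, quinoline, EtOAc) should give methyl (1S,2R)-2-[(3R,4R,7R)-9-acetoxy-4-ethenyl-3,4,7-trimethylnonyl]-1-methyl-3-oxocyclobutane-1-carboxylate F1. The alkene version of the same ring expansion ([Rh(C2H4)2Cl]2, DTBM-SEGPHOS in the enantiomer that matches the substrate, 1,4-dioxane, 25–60 °C) is the most developed variant and runs far below 130 °C; it should give methyl 15-acetoxy-2-oxohalimane-18-oate F2, in which the configuration at C10 is of no consequence. Dehydrogenation with IBX (DMSO, 70 °C) can only go toward C1–C10, because C4 carries no hydrogen, and comes back to the route at 26.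

Step 14. Half of the azaenolate has auxiliary and ortho ester pointing to opposite faces; if it is alkylated on the face the auxiliary disfavours, the configuration of the ring (C4/C5) is eroded relative to the chain, and the resulting diastereomer would be hard to remove. The fallback moves the choice of α-carbon from the hydrazone to a chiral base. Setting out from 18, enantioselective deprotonation with lithium bis[(R)-1-phenylethyl]amide and LiCl in the presence of Me3SiCl (THF, −100 °C) should give (S)-trimethyl{[3-methyl-3-(4-methyl-2,6,7-trioxabicyclo[2.2.2]octan-1-yl)cyclobut-1-en-1-yl]oxy}silane F3; which enantiomer of the amide is needed would have to be found in a first experiment. MeLi (THF, 0 °C) then frees the regiodefined lithium enolate, which is alkylated with 14 (THF/HMPA, −40 to 0 °C) trans to the ortho ester to give (2R,3S)-2-[(3R,4S,7R)-9-(tert-butyldimethylsilyloxy)-3,4,7-trimethyl-4-[(trimethylsilyl)ethynyl]nonyl]-3-methyl-3-(4-methyl-2,6,7-trioxabicyclo[2.2.2]octan-1-yl)cyclobutan-1-one F4. Condensation with 19, here only as a ketone mask, comes back to the route at 21.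

Step 15. The hydrazone may hydrolyse already in the acidic stage, so that the free ketone epimerises at C5 in the basic stage, or methanolysis of the hindered ester may stop short. The fallback replaces acyl transfer to methoxide by saponification and O-methylation. Setting out from 21, the PPTS stage alone gives 22, which is isolated; LiOH (THF/H2O, 40 °C) should cleave the diol ester and the alkynyl C–Si bond to give (1S,2R)-2-[(3R,4S,7R)-9-(tert-butyldimethylsilyloxy)-4-ethynyl-3,4,7-trimethylnonyl]-3-{[(2S)-2-(methoxymethyl)pyrrolidin-1-yl]imino}-1-methylcyclobutane-1-carboxylic acid F5. Me3SiCHN2 (toluene/MeOH, 0 °C) then methylates the carboxylic acid and comes back to the route at 23.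

Further compounds
F1 | step 18 | methyl (1S,2R)-2-[(3R,4R,7R)-9-acetoxy-4-ethenyl-3,4,7-trimethylnonyl]-1-methyl-3-oxocyclobutane-1-carboxylate | COC(=O)[C@@]1(C)CC(=O)[C@@H]1CC[C@@H](C)[C@@](C)(C=C)CC[C@@H](C)CCOC(C)=O
F2 | step 18 | methyl 15-acetoxy-2-oxohalimane-18-oate (C10 configuration open) | COC(=O)[C@@]1(C)CC(=O)CC2[C@@H]1CC[C@@H](C)[C@]2(C)CC[C@@H](C)CCOC(C)=O
F3 | step 14 | (S)-trimethyl{[3-methyl-3-(4-methyl-2,6,7-trioxabicyclo[2.2.2]octan-1-yl)cyclobut-1-en-1-yl]oxy}silane | CC12COC(OC1)(OC2)[C@@]3(C)CC(O[Si](C)(C)C)=C3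
F4 | step 14 | (2R,3S)-2-[(3R,4S,7R)-9-(tert-butyldimethylsilyloxy)-3,4,7-trimethyl-4-[(trimethylsilyl)ethynyl]nonyl]-3-methyl-3-(4-methyl-2,6,7-trioxabicyclo[2.2.2]octan-1-yl)cyclobutan-1-one | CC12COC(OC1)(OC2)[C@@]3(C)CC(=O)[C@@H]3CC[C@@H](C)[C@@](C)(C#C[Si](C)(C)C)CC[C@@H](C)CCO[Si](C)(C)C(C)(C)C
F5 | step 15 | (1S,2R)-2-[(3R,4S,7R)-9-(tert-butyldimethylsilyloxy)-4-ethynyl-3,4,7-trimethylnonyl]-3-{[(2S)-2-(methoxymethyl)pyrrolidin-1-yl]imino}-1-methylcyclobutane-1-carboxylic acid | OC(=O)[C@@]1(C)CC(=NN2CCC[C@H]2COC)[C@@H]1CC[C@@H](C)[C@@](C)(C#C)CC[C@@H](C)CCO[Si](C)(C)C(C)(C)C
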